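| setting | gamma | beta | spring | winter |
|---|---|---|---|---|
| substrate | 0.0062 M | 0.042 M | 0.012 M | 0.050 M |
| reagent | 0.060 M | 0.060 M | 0.0600 M | 0.0600 M |
| remark | run made earlier | run made earlier |  |  |
| time |  |  | 0.80 min | 3.0 min |
- gamma (time / min: target / %, substrate / %): 0.250: 15, 86; 0.500: 24, 71; 1.33: 52, 44; 3.00: 82, 21
- beta (time / min: target / %, substrate / %): 0.417: 18, 78; 1.00: 40, 53; 2.00: 54, 36; 3.00: 67, 22

(scatter of a reading: 2 percentage points)
1. the flask that ends with the higher amount of target, in percent of the substrate charged, or "neither" when 2 percentage points or less lies between them (spring / winter / neither)
2. final target, as a percentage of the substrate charged, in spring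
3. final target, as a percentage of the substrate charged, in winter
- percent here means substrate units held: one side product A or side product B counts as two
- steps that have been proposed: substrate + reagent -> target; 2 substrate -> side product A; substrate + target -> side product B

1. In a one-step world, substrate + reagent → target, and with [reagent] held still the substrate decays exponentially: the pseudo-first-order picture. The dilute gamma run comes close to this world, since its target and substrate together stay near the charge. Its substrate reading of 44% at 1.33 min gives a decay of 0.617 min⁻¹. Dividing by its [reagent] gives 10.3 M⁻¹ min⁻¹, the clock rate.

2. The clock of a flask is this rate times [reagent] times time, and the target share is one minus the exponential of minus the clock.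

3. Ceiling: [reagent] stays at its charge and no side step runs. Spring has a clock of 0.494, so 39.0%. Winter has 1.85, so 84.3%.

4. Floor: [reagent] stands from the start where the ceiling target leaves it. That is 0.0553 M in spring, giving 36.6%, and 0.0178 M in winter, giving 42.4%.

5. In each flask [reagent] starts at the charge and falls, so the clock lies between these two. Winter's floor stands above spring's ceiling. Side steps still take a share: the beta balance lacks 11.0% at its last reading. This reckoning takes winter's mean clock, which gives 69.9%, and subtracts that gap to reach 58.9%.

6. The forecast says winter, with 36% in spring and, for winter alone by a “hand stepwise integration with reagent depletion”, 61% in winter, a little above this reckoning for winter.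

7. The flasks give 37.7% in spring and 61.4% in winter, so winter ends higher.

    substrate + reagent → target (k = 0.174 M⁻¹ s⁻¹)
    2 substrate → side product A (k = 0.00819 M⁻¹ s⁻¹)
    substrate + target → side product B (k = 0.0264 M⁻¹ s⁻¹)

Spring lags mainly through its short time: the same flask given winter's time holds 79.1% of target, against 37.7%. The clock at that time is 1.85, and the simulated value stands beneath its ceiling of 84.3%.

Take the neighbour of winter with 0.015 M of reagent. Its clock at the charge is 0.463, a ceiling of 37.1%, but that charge, the limiting reagent, allows 30.0% of target. Taking the floor clock as nil, half the clock gives 20.7%, and the computed flask holds 19.1%.

The earlier runs and the new flask were generated by integration for substances that don't exist, noise included.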